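**Target:** (3R)-3-[2,4-dihydroxy-3-(3-methylbut-2-en-1-yl)phenyl]-7-hydroxy-5-methoxychromane-8-carbaldehyde (25), made by building ring B last around the prenyl-bearing carbon in a Danheiser benzannulation.

## Analysis of the target

The target is an isoflavan: a chroman (aromatic ring A fused to the oxygen heterocycle, ring C) that carries the resorcinol ring B on C3. C3 is the only stereocentre and is (R). It has no neighbouring stereocentre to lean on, so its configuration has to come from a chiral catalyst or reagent. Ring A is a fully differentiated phloroglucinol: methyl ether at C5, free phenol at C7, and a formyl group at C8 between O7 and O1, with C6 left open. Formylation of a finished 5,7-dioxygenated chroman would therefore have to choose C8 over C6. Ring B is a contiguous 1,2,3,4-tetrasubstituted resorcinol in which the prenyl-bearing C3' lies between the oxygenated carbons C2' and C4'. Alkylation of a resorcinol prefers the positions para to oxygen, so this is the pattern that substitution does not deliver cleanly. The prenyl group flanked by two free phenols cyclises to a dimethylchroman under acid. The salicylaldehyde and three phenols also rule out hydrogenolysis and strong oxidants at the end. The plan rests on ring B: it is assembled from open-chain pieces so that C3' enters already carrying the prenyl group, bonded on one side to the carbon that becomes C2'–OH and on the other to the carbon that carries the C4' oxygen.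

## Retrosynthetic reasoning

Target 25 is traced back to bis-silyl ether 24 by removal of two aryl silyl ethers with a fluoride source. Fluoride is chosen because the prenyl group between two phenols tolerates base but not acid.

The C8 aldehyde of 24 is traced through benzylic alcohol 23 to methyl ester 22. The C8 carbon is carried as an ester because an aldehyde would not survive the hydride, ylide, enolate and photochemical steps that come before. The ester is fixed on ring A from the first step, so no C8/C6 selection is ever required.

Ring B of 22 is cut at four bonds: C1'–C2', C2'–C3', C4'–C5' and C5'–C6'. This leads to dienyl diazo ketone 14 and siloxyalkyne 17. The cut is made here because it turns the awkward 1,2,3,4-pattern into the inherent polarity of a ketene and an oxygen-substituted alkyne. The alkyne carbon bearing the prenyl group must bond to the ketene carbonyl carbon, so prenyl has no other place to go than C3'. The forward reaction has to generate vinylketene 18, add 17 to it to give cyclobutenone 19, open this to dienylketene 20 and close ring B through cyclohexadienone 21. The C3 stereocentre rides along untouched as a substituent.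

Siloxyalkyne 17 is cut at the O–Si bond to ynolate 16. The C1–C2 bond of 16 comes from a one-carbon ester homologation of ethyl 4-methylpent-3-enoate 15, which already contains the prenyl unit.

Diazo ketone 14 is traced to methyl enone 12 through its activated diketone 13. This places the diazo carbon without an acid chloride and without diazomethane.

The C=C bond of 12 is cut to aldehyde 11 and stabilised ylide 10. Aldehyde 11 has an acidic hydrogen on the stereocentre and an aryloxy group in the β position, so it is generated from alcohol 9 and consumed in the same flask.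

Alcohol 9 is traced to carboxylic acid 8, and 8 to chromene acid 7 by addition of hydrogen across C3=C4. The free acid is the handle for the chiral hydrogenation catalyst. It is also chemically distinct from the C8 methyl ester, so the later reduction at C3 is selective without any protecting-group work.

Acid 7 comes from enal 6 by oxidation. Ring C of 6 is cut at O1–C2 and C3–C4 to salicylaldehyde 4 and acrolein 5. This forms the heterocycle and the trisubstituted alkene needed for the hydrogenation in one condensation.

Salicylaldehyde 4 is traced through dihydroxy aldehyde 3 and symmetric diol 2 to methyl 2,4,6-trihydroxybenzoate 1. The order is methylation of the only non-chelated hydroxyl, formylation of one of two equivalent ring positions, then silylation of the less hindered of the two remaining hydroxyls. The symmetry of 1 and 2 does most of the regiochemical work.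

## Alternatives that were turned down

Alternative 1: Ring C is cut at C3–C4 and O1–C2. In the forward direction ring A sulfone A3 releases an ortho-quinone methide under base. The chiral enamine formed from arylacetaldehyde A2 and a secondary amine catalyst attacks the exocyclic carbon (C4), and the phenoxide closes on the aldehyde carbon to give lactol A1 with C3 set. In its favour, the union is convergent, the stereocentre is made catalytically with ring B already attached, and the step count after the union is low. On convergence and on setting C3 late it is at least as strong as the chosen plan. Against it for this target: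
- A2 already contains the prenyl group between two oxygens, so the hardest structural problem is moved into a starting material.
- The hindered, doubly ortho-substituted A2 must form an enamine.
- C3 in A1 is benzylic and sits next to a masked aldehyde, so the lactol–hydroxy aldehyde equilibrium offers a path to enolisation and loss of configuration.
- Removing the C2 hydroxyl needs ionic reduction under a Lewis or Brønsted acid, the conditions that cyclise the prenyl group onto an ortho oxygen.

The chosen route offers in its place an unambiguous construction of ring B from 14 and 17 and a stereocentre that is set on a configurationally stable carboxylic acid.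

Alternative 2: Ring A is cut at C4a–C8a and C7–C8. In the forward direction the silyloxyfuran of precursor A5 adds intramolecularly across the tethered β-alkoxyacrylate. The oxygen-bridged adduct then loses silanol and water to give A4, with rings A and C formed together. In its favour, the tether fixes the ring A pattern (C5 methoxy, C7 hydroxyl, C8 ester) completely. The three regiochemical operations on ring A in the chosen route (steps 1 to 3) have no counterpart there, and on this point the alternative is stronger. Against it:
- A5 must already hold the C3 stereocentre on an open chain and the prenylated ring B, so two separate problems remain unsolved upstream.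
- The silyloxyfuran is hydrolytically fragile.
- A β-alkoxyacrylate is a donor-substituted, sluggish dienophile.
- Aromatisation by loss of water from the bridge calls for acid, with the prenyl group present.
- The linear sequence to A5 would be long.

The chosen route accepts ordinary phloroglucinol chemistry for ring A and spends its one demanding step on ring B, where the real difficulty lies.

Alternative 3: The bonds cut are O1–C8a and C8–CHO. In the forward direction fluoroarene A7 is lithiated at C8 between fluorine and the acetal-protected oxygen. Loss of lithium fluoride gives the C8–C8a aryne, the tethered alkoxide adds at C8a to close ring C, and the resulting C8 aryllithium is trapped with a formamide to give tris-acetal A6. In its favour, one operation closes ring C and places the formyl group at C8 with complete regiocontrol. No ester reduction and re-oxidation is needed, which saves two steps at the end; here the alternative is clearly stronger than the chosen plan. Against it: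
- The three acetal groups of A6 must come off under acid, with a prenyl group between two phenols and a salicylaldehyde present.
- The excess alkyllithium has other sites on ring B to attack (C5' next to an acetal oxygen, and the benzylic and allylic methylene of the prenyl group).
- A7 needs both the prenylated ring B and an acyclic 2,3-diarylpropanol stereocentre, each a synthesis of its own.

The chosen route ends with a fluoride deprotection that the prenyl resorcinol tolerates, and it builds ring B instead of importing it.

Key step: step 11

Remark on protecting groups: the C7 oxygen is carried as a triisopropylsilyl ether. It must pass carbonate base, hydride and enolate chemistry, it migrates less readily than smaller silyl groups, and it leaves together with the C4' silyl ether in the last step.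

Assumption: the (R) hand of the bisphosphine is taken to give the (3S) acid 8, by analogy with (E)-α-alkylcinnamic acids. If the first run shows the opposite sense, the antipodal ligand is used.

## Route

Step 1
Reactants: 1 methyl 2,4,6-trihydroxybenzoate
Product: 2 methyl 2,6-dihydroxy-4-methoxybenzoate
Conditions: Me2SO4 (1.0 equiv), K2CO3 (1.0 equiv), acetone, 0 °C → rt
Reagents that add atoms: dimethyl sulfate, COS(=O)(=O)OC
Why: Selective phenol O-methylation: the C4 hydroxyl is para to the ester, the most acidic, and the only one not held in a hydrogen bond to the ester carbonyl, so one equivalent of a hard methylating agent with a weak base should alkylate it first.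

Step 2
Reactants: 2 methyl 2,6-dihydroxy-4-methoxybenzoate
Product: 3 methyl 3-formyl-2,6-dihydroxy-4-methoxybenzoate
Conditions: POCl3, DMF, MeCN, 0 °C → rt; then H2O, 50 °C
Reagents that add atoms: N,N-dimethylformamide, CN(C)C=O; water, O
Why: Vilsmeier–Haack formylation of a phloroglucinol-type ring; the two open positions of 2 are equivalent, so only one aldehyde can form, and the first formyl group deactivates the ring against a second.

Step 3
Reactants: 3 methyl 3-formyl-2,6-dihydroxy-4-methoxybenzoate
Product: 4 methyl 3-formyl-2-hydroxy-4-methoxy-6-[(triisopropylsilyl)oxy]benzoate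
Conditions: i-Pr3SiCl (1.05 equiv), imidazole, DMF, 0 °C → rt
Reagents that add atoms: chlorotri(propan-2-yl)silane, CC(C)[Si](Cl)(C(C)C)C(C)C
Why: Regioselective O-silylation: the C2 hydroxyl is flanked by the formyl and ester groups and chelated to the aldehyde, whereas the C6 hydroxyl has an open ortho position, so the bulky silyl chloride should react at C6, as in the 4-O-silylation of 2,4-dihydroxybenzaldehydes.

Step 4
Reactants: 4 methyl 3-formyl-2-hydroxy-4-methoxy-6-[(triisopropylsilyl)oxy]benzoate; 5 acrolein
Product: 6 methyl 3-formyl-5-methoxy-7-[(triisopropylsilyl)oxy]-2H-chromene-8-carboxylate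
Conditions: acrolein (2 equiv), K2CO3, 1,4-dioxane, 100 °C
Reagents that add atoms: none
Why: Domino oxa-Michael addition and aldol condensation: the phenoxide adds to acrolein (O1–C2), the enolate attacks the ortho formyl group (C3–C4) and water is lost; the only free hydroxyl is the one ortho to the aldehyde.

Step 5
Reactants: 6 methyl 3-formyl-5-methoxy-7-[(triisopropylsilyl)oxy]-2H-chromene-8-carboxylate
Product: 7 5-methoxy-8-(methoxycarbonyl)-7-[(triisopropylsilyl)oxy]-2H-chromene-3-carboxylic acid
Conditions: NaClO2, NaH2PO4, 2-methylbut-2-ene, t-BuOH/H2O, rt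
Reagents that add atoms: sodium chlorite, [Na+].[O-]Cl=O
Why: Pinnick oxidation of an enal to the acid; the alkene scavenger removes hypochlorous acid before it can chlorinate the electron-rich ring, and the mild pH leaves the silyl ether and the ester alone.

Step 6
Reactants: 7 5-methoxy-8-(methoxycarbonyl)-7-[(triisopropylsilyl)oxy]-2H-chromene-3-carboxylic acid
Product: 8 (3S)-5-methoxy-8-(methoxycarbonyl)-7-[(triisopropylsilyl)oxy]chromane-3-carboxylic acid
Conditions: Ru(OAc)2[(R)-H8-BINAP] (1 mol %), H2 (5 bar), MeOH, 25 °C
Reagents that add atoms: none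
Why: Carboxylate-directed asymmetric hydrogenation of a cyclic (E)-α-alkylcinnamic acid; the acid binds the ruthenium dicarboxylate and the chiral bisphosphine selects the alkene face, which sets C3; the descriptor is (S) here only because the carboxyl group outranks C2.

Step 7
Reactants: 8 (3S)-5-methoxy-8-(methoxycarbonyl)-7-[(triisopropylsilyl)oxy]chromane-3-carboxylic acid
Product: 9 methyl (3R)-3-(hydroxymethyl)-5-methoxy-7-[(triisopropylsilyl)oxy]chromane-8-carboxylate
Conditions: BH3·SMe2, THF, 0 °C → rt; MeOH quench
Reagents that add atoms: none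
Why: Chemoselective borane reduction of a carboxylic acid through its acyloxyborane; the hindered aromatic methyl ester at C8 is not reduced and C3 is untouched (the change to R is a priority change only).

Step 8
Reactants: 9 methyl (3R)-3-(hydroxymethyl)-5-methoxy-7-[(triisopropylsilyl)oxy]chromane-8-carboxylate; 10 1-(triphenyl-λ5-phosphanylidene)propan-2-one
Product: 12 methyl (3R)-5-methoxy-3-[(1E)-3-oxobut-1-en-1-yl]-7-[(triisopropylsilyl)oxy]chromane-8-carboxylate, via aldehyde 11 (not isolated)
Conditions: Dess–Martin periodinane, NaHCO3, CH2Cl2, 0 °C → rt; then 10, rt → 40 °C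
Reagents that add atoms: none
Why: Dess–Martin oxidation followed in the same flask by Wittig olefination with a stabilised ylide, which is E-selective and needs no added base; trapping 11 as it forms limits enolisation at C3 and β-elimination of the ring aryloxide.

Step 9
Reactants: 12 methyl (3R)-5-methoxy-3-[(1E)-3-oxobut-1-en-1-yl]-7-[(triisopropylsilyl)oxy]chromane-8-carboxylate
Product: 14 methyl (3R)-3-[(1E)-4-diazo-3-oxobut-1-en-1-yl]-5-methoxy-7-[(triisopropylsilyl)oxy]chromane-8-carboxylate, via trifluoroacetyl diketone 13 (not isolated)
Conditions: LiN(SiMe3)2, THF, −78 °C; CF3CO2CH2CF3; then MeSO2N3, Et3N, H2O, MeCN, rt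
Reagents that add atoms: methanesulfonyl azide, CS(=O)(=O)N=[N+]=[N-]
Why: Detrifluoroacetylative diazo transfer (Regitz type): the kinetic enolate forms at the methyl group, Claisen acylation gives the activated diketone, and diazo transfer with loss of the trifluoroacetyl group to the sulfonamide gives the diazo ketone; C3 is γ to the ketone and is not deprotonated under kinetic control.

Step 10
Reactants: 15 ethyl 4-methylpent-3-enoate
Product: 17 5-methyl-1-[(triisopropylsilyl)oxy]hex-4-en-1-yne, via lithium ynolate 16 (not isolated)
Conditions: CH2Br2, lithium 2,2,6,6-tetramethylpiperidide, THF, −78 °C; 15; n-BuLi, −78 → 0 °C; then i-Pr3SiCl, −78 °C → rt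
Reagents that add atoms: dibromomethane, BrCBr; chlorotri(propan-2-yl)silane, CC(C)[Si](Cl)(C(C)C)C(C)C
Why: Kowalski ester homologation: dibromomethyllithium adds to the ester, bromine–lithium exchange and 1,2-shift of the prenyl-bearing carbon give the ynolate, and the bulky silyl chloride silylates it on oxygen.

Step 11
Reactants: 14 methyl (3R)-3-[(1E)-4-diazo-3-oxobut-1-en-1-yl]-5-methoxy-7-[(triisopropylsilyl)oxy]chromane-8-carboxylate; 17 5-methyl-1-[(triisopropylsilyl)oxy]hex-4-en-1-yne
Product: 22 methyl (3R)-3-{2-hydroxy-3-(3-methylbut-2-en-1-yl)-4-[(triisopropylsilyl)oxy]phenyl}-5-methoxy-7-[(triisopropylsilyl)oxy]chromane-8-carboxylate, via vinylketene 18 (not isolated), via 4-vinylcyclobutenone 19 (not isolated), via dienylketene 20 (not isolated), via cyclohexadienone 21 (not isolated)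
Conditions: 17 (2 equiv), hν (300 nm), degassed ClCH2CH2Cl, rt; then 80 °C
Reagents that add atoms: none
Why: Light expels N2 from 14 and the alkenyl group shifts to the carbene carbon (Wolff rearrangement, new C5'–C6' bond) to give vinylketene 18. Alkyne 17 is polarised by its oxygen, so its prenyl-bearing carbon attacks the ketene carbonyl carbon (C2'–C3') and its oxygen-bearing carbon closes onto the ketene terminus (C4'–C5'), a regiospecific [2+2] cycloaddition that gives 19. Heating opens 19 by reversible 4π electrocyclic cleavage to dienylketene 20, and ring B closes by thermal disrotatory 6π electrocyclisation between the ketene carbon and the alkene terminus (C1'–C2'); enolisation of 21 then gives the phenol. The closest known reaction type is the Danheiser benzannulation in its photochemical Wolff form with a siloxyalkyne as the ketene partner. No stereocentre is created, since the sp3 carbons of 19 and 21 disappear on aromatisation, and C3 is only a substituent on the alkene terminus and takes part in no bond change. The selectivity the step needs is the orientation of the [2+2] addition; the oxygen polarisation of 17 secures it, puts the prenyl carbon between the new C2' hydroxyl and the C4' silyl ether, and leaves the two oxygens differentiated. The E alkene of 14 keeps the C3 hydrogen away from the ketene carbon, so a [1,5]-hydrogen shift should not compete.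

Step 12
Reactants: 22 methyl (3R)-3-{2-hydroxy-3-(3-methylbut-2-en-1-yl)-4-[(triisopropylsilyl)oxy]phenyl}-5-methoxy-7-[(triisopropylsilyl)oxy]chromane-8-carboxylate
Product: 23 [(3R)-3-{2-hydroxy-3-(3-methylbut-2-en-1-yl)-4-[(triisopropylsilyl)oxy]phenyl}-5-methoxy-7-[(triisopropylsilyl)oxy]chroman-8-yl]methanol
Conditions: i-Bu2AlH (5 equiv), CH2Cl2, −78 → 0 °C; aqueous potassium sodium tartrate
Reagents that add atoms: none
Why: Hydride reduction of the aryl ester to the benzylic alcohol; the free phenol is carried as its aluminium phenoxide, the bulky silyl ethers resist the reagent, and the neutral work-up protects the electron-rich benzylic alcohol from ionisation.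

Step 13
Reactants: 23 [(3R)-3-{2-hydroxy-3-(3-methylbut-2-en-1-yl)-4-[(triisopropylsilyl)oxy]phenyl}-5-methoxy-7-[(triisopropylsilyl)oxy]chroman-8-yl]methanol
Product: 24 (3R)-3-{2-hydroxy-3-(3-methylbut-2-en-1-yl)-4-[(triisopropylsilyl)oxy]phenyl}-5-methoxy-7-[(triisopropylsilyl)oxy]chromane-8-carbaldehyde
Conditions: MnO2 (activated, excess), CH2Cl2, rt
Reagents that add atoms: none
Why: Manganese dioxide oxidation, selective for the activated benzylic alcohol; the prenyl alkene and the hindered resorcinol-type phenol should be left untouched under these neutral heterogeneous conditions.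

Step 14
Reactants: 24 (3R)-3-{2-hydroxy-3-(3-methylbut-2-en-1-yl)-4-[(triisopropylsilyl)oxy]phenyl}-5-methoxy-7-[(triisopropylsilyl)oxy]chromane-8-carbaldehyde
Product: 25 (3R)-3-[2,4-dihydroxy-3-(3-methylbut-2-en-1-yl)phenyl]-7-hydroxy-5-methoxychromane-8-carbaldehyde
Conditions: Bu4NF, AcOH, THF, 0 °C → rt
Reagents that add atoms: none
Why: Fluoride cleavage of both aryl silyl ethers; buffering with acetic acid keeps the phenoxides protonated, and no acid strong enough to cyclise the prenyl group onto a neighbouring phenol is present.

## Compound list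

1 | methyl 2,4,6-trihydroxybenzoate | COC(=O)c1c(O)cc(O)cc1O | starting material
2 | methyl 2,6-dihydroxy-4-methoxybenzoate | COC(=O)c1c(O)cc(OC)cc1O | intermediate
3 | methyl 3-formyl-2,6-dihydroxy-4-methoxybenzoate | COC(=O)c1c(O)cc(OC)c(C=O)c1O | intermediate
4 | methyl 3-formyl-2-hydroxy-4-methoxy-6-[(triisopropylsilyl)oxy]benzoate | COC(=O)c1c(O[Si](C(C)C)(C(C)C)C(C)C)cc(OC)c(C=O)c1O | intermediate
5 | acrolein (prop-2-enal) | C=CC=O | starting material
6 | methyl 3-formyl-5-methoxy-7-[(triisopropylsilyl)oxy]-2H-chromene-8-carboxylate | COc1cc(O[Si](C(C)C)(C(C)C)C(C)C)c(C(=O)OC)c2c1C=C(C=O)CO2 | intermediate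
7 | 5-methoxy-8-(methoxycarbonyl)-7-[(triisopropylsilyl)oxy]-2H-chromene-3-carboxylic acid | COc1cc(O[Si](C(C)C)(C(C)C)C(C)C)c(C(=O)OC)c2c1C=C(C(=O)O)CO2 | intermediate
8 | (3S)-5-methoxy-8-(methoxycarbonyl)-7-[(triisopropylsilyl)oxy]chromane-3-carboxylic acid | COc1cc(O[Si](C(C)C)(C(C)C)C(C)C)c(C(=O)OC)c2c1C[C@H](C(=O)O)CO2 | intermediate
9 | methyl (3R)-3-(hydroxymethyl)-5-methoxy-7-[(triisopropylsilyl)oxy]chromane-8-carboxylate | COc1cc(O[Si](C(C)C)(C(C)C)C(C)C)c(C(=O)OC)c2c1C[C@H](CO)CO2 | intermediate
10 | 1-(triphenyl-λ5-phosphanylidene)propan-2-one | CC(=O)C=P(c1ccccc1)(c1ccccc1)c1ccccc1 | starting material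
11 | methyl (3S)-3-formyl-5-methoxy-7-[(triisopropylsilyl)oxy]chromane-8-carboxylate | COc1cc(O[Si](C(C)C)(C(C)C)C(C)C)c(C(=O)OC)c2c1C[C@H](C=O)CO2 | intermediate (not isolated)
12 | methyl (3R)-5-methoxy-3-[(1E)-3-oxobut-1-en-1-yl]-7-[(triisopropylsilyl)oxy]chromane-8-carboxylate | COc1cc(O[Si](C(C)C)(C(C)C)C(C)C)c(C(=O)OC)c2c1C[C@H](/C=C/C(C)=O)CO2 | intermediate
13 | methyl (3R)-5-methoxy-3-[(1E)-6,6,6-trifluoro-3,5-dioxohex-1-en-1-yl]-7-[(triisopropylsilyl)oxy]chromane-8-carboxylate | COc1cc(O[Si](C(C)C)(C(C)C)C(C)C)c(C(=O)OC)c2c1C[C@H](/C=C/C(=O)CC(=O)C(F)(F)F)CO2 | intermediate (not isolated)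
14 | methyl (3R)-3-[(1E)-4-diazo-3-oxobut-1-en-1-yl]-5-methoxy-7-[(triisopropylsilyl)oxy]chromane-8-carboxylate | COc1cc(O[Si](C(C)C)(C(C)C)C(C)C)c(C(=O)OC)c2c1C[C@H](/C=C/C(=O)C=[N+]=[N-])CO2 | intermediate
15 | ethyl 4-methylpent-3-enoate | CCOC(=O)CC=C(C)C | starting material
16 | lithium 5-methylhex-4-en-1-yn-1-olate | CC(C)=CCC#C[O-].[Li+] | intermediate (not isolated)
17 | 5-methyl-1-[(triisopropylsilyl)oxy]hex-4-en-1-yne | CC(C)=CCC#CO[Si](C(C)C)(C(C)C)C(C)C | intermediate
18 | methyl (3R)-5-methoxy-3-[(1E)-4-oxobuta-1,3-dien-1-yl]-7-[(triisopropylsilyl)oxy]chromane-8-carboxylate | COc1cc(O[Si](C(C)C)(C(C)C)C(C)C)c(C(=O)OC)c2c1C[C@H](/C=C/C=C=O)CO2 | intermediate (not isolated)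
19 | methyl (3R)-5-methoxy-3-[(1E)-2-{3-(3-methylbut-2-en-1-yl)-4-oxo-2-[(triisopropylsilyl)oxy]cyclobut-2-en-1-yl}ethenyl]-7-[(triisopropylsilyl)oxy]chromane-8-carboxylate (either configuration at the cyclobutenone sp3 carbon) | COc1cc(O[Si](C(C)C)(C(C)C)C(C)C)c(C(=O)OC)c2c1C[C@H](/C=C/C1C(=O)C(CC=C(C)C)=C1O[Si](C(C)C)(C(C)C)C(C)C)CO2 | intermediate (not isolated)
20 | methyl (3R)-5-methoxy-3-[(1E,3E)-5-(3-methylbut-2-en-1-yl)-6-oxo-4-[(triisopropylsilyl)oxy]hexa-1,3,5-trien-1-yl]-7-[(triisopropylsilyl)oxy]chromane-8-carboxylate (carbon chain cis across C3=C4 of the triene) | COc1cc(O[Si](C(C)C)(C(C)C)C(C)C)c(C(=O)OC)c2c1C[C@H](/C=C/C=C(/O[Si](C(C)C)(C(C)C)C(C)C)C(CC=C(C)C)=C=O)CO2 | intermediate (not isolated)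
21 | methyl (3R)-5-methoxy-3-{5-(3-methylbut-2-en-1-yl)-6-oxo-4-[(triisopropylsilyl)oxy]cyclohexa-2,4-dien-1-yl}-7-[(triisopropylsilyl)oxy]chromane-8-carboxylate (either configuration at the ring sp3 carbon) | COc1cc(O[Si](C(C)C)(C(C)C)C(C)C)c(C(=O)OC)c2c1C[C@H](C1C=CC(O[Si](C(C)C)(C(C)C)C(C)C)=C(CC=C(C)C)C1=O)CO2 | intermediate (not isolated)
22 | methyl (3R)-3-{2-hydroxy-3-(3-methylbut-2-en-1-yl)-4-[(triisopropylsilyl)oxy]phenyl}-5-methoxy-7-[(triisopropylsilyl)oxy]chromane-8-carboxylate | COc1cc(O[Si](C(C)C)(C(C)C)C(C)C)c(C(=O)OC)c2c1C[C@H](c1ccc(O[Si](C(C)C)(C(C)C)C(C)C)c(CC=C(C)C)c1O)CO2 | intermediate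
23 | [(3R)-3-{2-hydroxy-3-(3-methylbut-2-en-1-yl)-4-[(triisopropylsilyl)oxy]phenyl}-5-methoxy-7-[(triisopropylsilyl)oxy]chroman-8-yl]methanol | COc1cc(O[Si](C(C)C)(C(C)C)C(C)C)c(CO)c2c1C[C@H](c1ccc(O[Si](C(C)C)(C(C)C)C(C)C)c(CC=C(C)C)c1O)CO2 | intermediate
24 | (3R)-3-{2-hydroxy-3-(3-methylbut-2-en-1-yl)-4-[(triisopropylsilyl)oxy]phenyl}-5-methoxy-7-[(triisopropylsilyl)oxy]chromane-8-carbaldehyde | COc1cc(O[Si](C(C)C)(C(C)C)C(C)C)c(C=O)c2c1C[C@H](c1ccc(O[Si](C(C)C)(C(C)C)C(C)C)c(CC=C(C)C)c1O)CO2 | intermediate
25 | (3R)-3-[2,4-dihydroxy-3-(3-methylbut-2-en-1-yl)phenyl]-7-hydroxy-5-methoxychromane-8-carbaldehyde | COc1cc(O)c(C=O)c2c1C[C@H](c1ccc(O)c(CC=C(C)C)c1O)CO2 | target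

## Step count and risks

Total step count: 14. Longest linear sequence: 13 steps (steps 1 to 9 and 11 to 14); step 10 is a one-step side branch.

Least certain steps:

Step 11 (key step). The most likely failure is inefficient photochemical ketene formation. Ring A absorbs in the same region as the diazo ketone, and light can also isomerise the alkene of 14 to the Z form, whose vinylketene is lost by a [1,5]-hydrogen shift. Acylation of the product phenol by unreacted ketene and a silyl shift in 17 on prolonged heating are lesser losses. The fallback generates the same vinylketene without light. It sets out from 14: silver-promoted Wolff rearrangement in aqueous THF (PhCO2Ag, Et3N) gives (3E)-4-[(3R)-5-methoxy-8-(methoxycarbonyl)-7-[(triisopropylsilyl)oxy]chroman-3-yl]but-3-enoic acid F1. Oxalyl chloride converts this to the acid chloride F2. Slow addition of Et3N to F2 in the presence of 17 eliminates HCl to give 18, which adds to 17 in the dark to form 19, and heating to 80 °C carries 19 through 20 and 21. The fallback comes back to the route at 22.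

Step 10. The α-hydrogens of 15 are both allylic and next to the ester, so deprotonation to a dienolate may outrun addition of dibromomethyllithium, returning conjugated ester or self-condensation products. The fallback avoids any nucleophilic addition to the ester. It sets out from 15: reduction with i-Bu2AlH at −78 °C gives 4-methylpent-3-enal F3. Corey–Fuchs olefination (CBr4, PPh3) gives 1,1-dibromo-5-methylhexa-1,4-diene F4. Two equivalents of n-BuLi convert F4 into lithium 5-methylhex-4-en-1-yn-1-ide F5, which is oxidised in the same flask with LiOOt-Bu. This returns to the route at ynolate 16, which is silylated as in step 10.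

Step 4. The phenoxide of 4 is stabilised by two ortho carbonyl groups and may add to acrolein slowly. Prolonged heating with carbonate and the water formed could then cleave the activated aryl silyl ether. The fallback changes both the partner and the mechanism. It sets out from 4: a Morita–Baylis–Hillman reaction with tert-butyl acrylate and DABCO at room temperature, followed by conjugate ring closure and loss of water, gives 3-tert-butyl 8-methyl 5-methoxy-7-[(triisopropylsilyl)oxy]-2H-chromene-3,8-dicarboxylate F6. Trifluoroacetic acid in CH2Cl2 at 0 °C removes the tert-butyl group. The fallback comes back at acid 7 and makes step 5 unnecessary.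

Step 3. Both hydroxyls of 3 are hydrogen-bonded to carbonyl groups, so silylation may be slow and may partly go to the C2 oxygen or to both. The fallback reverses the order, so that the symmetry of 2 removes the choice. It sets out from 2: monosilylation (i-Pr3SiCl, imidazole) gives methyl 2-hydroxy-4-methoxy-6-[(triisopropylsilyl)oxy]benzoate F7. Magnesium-mediated ortho-formylation (MgCl2, Et3N, paraformaldehyde, MeCN, reflux) can only place the formyl group next to the free hydroxyl. The fallback comes back at 4 and replaces steps 2 and 3.

Step 6. The trisubstituted, electron-rich styrene-type alkene may be hydrogenated with insufficient facial selectivity, or with the opposite sense to the one assumed. The fallback replaces catalyst control by a resolution. It sets out from 7: hydrogenation over Pd/C gives the racemic acid F8. Activation as the pivalic mixed anhydride and reaction with lithiated (4S)-4-benzyl-1,3-oxazolidin-2-one gives the two diastereomeric imides, which are separated by chromatography. These are (4S)-4-benzyl-3-{[(3S)-5-methoxy-8-(methoxycarbonyl)-7-[(triisopropylsilyl)oxy]chroman-3-yl]carbonyl}-1,3-oxazolidin-2-one F9 and its (3R) diastereomer F10. Reduction of F9 with LiBH4 releases the auxiliary and comes back to the route at alcohol 9, so step 7 is not needed.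

## Further compounds

F1 | step 11 | (3E)-4-[(3R)-5-methoxy-8-(methoxycarbonyl)-7-[(triisopropylsilyl)oxy]chroman-3-yl]but-3-enoic acid | COc1cc(O[Si](C(C)C)(C(C)C)C(C)C)c(C(=O)OC)c2c1C[C@H](/C=C/CC(=O)O)CO2
F2 | step 11 | (3E)-4-[(3R)-5-methoxy-8-(methoxycarbonyl)-7-[(triisopropylsilyl)oxy]chroman-3-yl]but-3-enoyl chloride | COc1cc(O[Si](C(C)C)(C(C)C)C(C)C)c(C(=O)OC)c2c1C[C@H](/C=C/CC(=O)Cl)CO2
F3 | step 10 | 4-methylpent-3-enal | CC(C)=CCC=O
F4 | step 10 | 1,1-dibromo-5-methylhexa-1,4-diene | CC(C)=CCC=C(Br)Br
F5 | step 10 | lithium 5-methylhex-4-en-1-yn-1-ide | CC(C)=CCC#[C-].[Li+]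
F6 | step 4 | 3-tert-butyl 8-methyl 5-methoxy-7-[(triisopropylsilyl)oxy]-2H-chromene-3,8-dicarboxylate | COc1cc(O[Si](C(C)C)(C(C)C)C(C)C)c(C(=O)OC)c2c1C=C(C(=O)OC(C)(C)C)CO2
F7 | step 3 | methyl 2-hydroxy-4-methoxy-6-[(triisopropylsilyl)oxy]benzoate | COC(=O)c1c(O)cc(OC)cc1O[Si](C(C)C)(C(C)C)C(C)C
F8 | step 6 | racemic 5-methoxy-8-(methoxycarbonyl)-7-[(triisopropylsilyl)oxy]chromane-3-carboxylic acid | COc1cc(O[Si](C(C)C)(C(C)C)C(C)C)c(C(=O)OC)c2c1CC(C(=O)O)CO2
F9 | step 6 | (4S)-4-benzyl-3-{[(3S)-5-methoxy-8-(methoxycarbonyl)-7-[(triisopropylsilyl)oxy]chroman-3-yl]carbonyl}-1,3-oxazolidin-2-one | COc1cc(O[Si](C(C)C)(C(C)C)C(C)C)c(C(=O)OC)c2c1C[C@H](C(=O)N1[C@@H](Cc3ccccc3)COC1=O)CO2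
F10 | step 6 | (4S)-4-benzyl-3-{[(3R)-5-methoxy-8-(methoxycarbonyl)-7-[(triisopropylsilyl)oxy]chroman-3-yl]carbonyl}-1,3-oxazolidin-2-one | COc1cc(O[Si](C(C)C)(C(C)C)C(C)C)c(C(=O)OC)c2c1C[C@@H](C(=O)N1[C@@H](Cc3ccccc3)COC1=O)CO2
A1 | alternative 1 | methyl (3R)-3-{2,4-bis[(tert-butyldimethylsilyl)oxy]-3-(3-methylbut-2-en-1-yl)phenyl}-2-hydroxy-5-methoxy-7-[(triisopropylsilyl)oxy]chromane-8-carboxylate (mixture at C2) | COc1cc(O[Si](C(C)C)(C(C)C)C(C)C)c(C(=O)OC)c2c1C[C@H](c1ccc(O[Si](C)(C)C(C)(C)C)c(CC=C(C)C)c1O[Si](C)(C)C(C)(C)C)C(O)O2
A2 | alternative 1 | {2,4-bis[(tert-butyldimethylsilyl)oxy]-3-(3-methylbut-2-en-1-yl)phenyl}acetaldehyde | O=CCc1ccc(O[Si](C)(C)C(C)(C)C)c(CC=C(C)C)c1O[Si](C)(C)C(C)(C)C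
A3 | alternative 1 | methyl 2-hydroxy-4-methoxy-3-[(4-methylbenzenesulfonyl)methyl]-6-[(triisopropylsilyl)oxy]benzoate | COc1cc(O[Si](C(C)C)(C(C)C)C(C)C)c(C(=O)OC)c(O)c1CS(=O)(=O)c1ccc(C)cc1
A4 | alternative 2 | methyl (3R)-3-{2,4-bis[(tert-butyldimethylsilyl)oxy]-3-(3-methylbut-2-en-1-yl)phenyl}-7-hydroxy-5-methoxychromane-8-carboxylate | COc1cc(O)c(C(=O)OC)c2c1C[C@H](c1ccc(O[Si](C)(C)C(C)(C)C)c(CC=C(C)C)c1O[Si](C)(C)C(C)(C)C)CO2
A5 | alternative 2 | methyl (2E)-3-[(2R)-2-{2,4-bis[(tert-butyldimethylsilyl)oxy]-3-(3-methylbut-2-en-1-yl)phenyl}-3-{5-[(tert-butyldimethylsilyl)oxy]-3-methoxyfuran-2-yl}propoxy]prop-2-enoate | COC(=O)/C=C/OC[C@H](Cc1oc(O[Si](C)(C)C(C)(C)C)cc1OC)c1ccc(O[Si](C)(C)C(C)(C)C)c(CC=C(C)C)c1O[Si](C)(C)C(C)(C)C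
A6 | alternative 3 | (3R)-3-[2,4-bis(methoxymethoxy)-3-(3-methylbut-2-en-1-yl)phenyl]-5-methoxy-7-(methoxymethoxy)chromane-8-carbaldehyde | COc1cc(OCOC)c(C=O)c2c1C[C@H](c1ccc(OCOC)c(CC=C(C)C)c1OCOC)CO2
A7 | alternative 3 | (2R)-2-[2,4-bis(methoxymethoxy)-3-(3-methylbut-2-en-1-yl)phenyl]-3-[2-fluoro-6-methoxy-4-(methoxymethoxy)phenyl]propan-1-ol | COc1cc(OCOC)cc(F)c1C[C@@H](CO)c1ccc(OCOC)c(CC=C(C)C)c1OCOC
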